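## Retrosynthetic overview

1. Target 19 comes from the tertiary boronic ester 17 by replacing the C2–B bond with C2–H (retention) and removing the silyl group; boron is a temporary activating group on C2.
2. Key disconnection, C2–C(aryl): 3,4,5-trimethoxyphenyllithium plus the cyclic alkenylboronic ester 13 (a 4,5-dihydrofuran, O1–C2(B)=C3). Protonation of the derived boronate complex at C3 drives the aryl group from boron to C2 and creates C2 and C3 together, both relayed from C4.
3. Enabling feature: the ring oxygen O1 on the aryl-bearing carbon C2 of the oxolane. It lets C2–C3 be taken back to a ketene-acetal-level enol ether O1–C2=C3 with nucleophilic C3, flanked by the single sp3 stereocentre C4 that carries the 2,4,5-trimethoxybenzyl group.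
4. 13 comes from the ketene acetal phosphate 12, and 12 from the α-hydroxymethylated (R)-β-benzyl-γ-butyrolactone 7.
5. Ring order: the oxolane ring is formed once, as lactone 7 (Stobbe condensation, catalytic asymmetric hydrogenation that sets C4, ester reduction and lactonisation), and is never opened again; both arenes are bought.

Key step: step 8

Remark: lactones 9 and 10 are drawn as the expected trans (3S,4R) isomers, but the C3 configuration at that stage does not matter because C3 is made planar in step 6. The hand of the Et-DuPhos ligand in step 2 is assumed to be the one that delivers (R)-5; both antipodes are commercial.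

## Route

Step 1
Reactants: 1 2,4,5-trimethoxybenzaldehyde; 2 dimethyl succinate
Product: 4 (E)-3-(methoxycarbonyl)-4-(2,4,5-trimethoxyphenyl)but-3-enoic acid, via paraconic ester lactone 3 (not isolated)
Conditions: NaOMe, MeOH, reflux; then aq HCl
Reagents that add atoms: none
Why: Stobbe condensation: the succinate enolate adds to the aldehyde, the aldolate closes to lactone 3, and irreversible E1cB ring opening gives the (E)-alkylidene half-ester as its carboxylate; no stereocentre is formed.

Step 2
Reactants: 4 (E)-3-(methoxycarbonyl)-4-(2,4,5-trimethoxyphenyl)but-3-enoic acid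
Product: 5 (R)-3-(methoxycarbonyl)-4-(2,4,5-trimethoxyphenyl)butanoic acid
Conditions: H2 (5 bar), [Rh(cod)(Et-DuPhos)]BF4 (0.5 mol %), NaOMe (10 mol %), MeOH, rt
Reagents that add atoms: none
Why: Rh(I)–bisphospholane asymmetric hydrogenation of a Stobbe-type itaconate half-ester, in which the carboxylate binds the metal and the catalyst alone sets the stereocentre that becomes C4 of the oxolane (R).

Step 3
Reactants: 5 (R)-3-(methoxycarbonyl)-4-(2,4,5-trimethoxyphenyl)butanoic acid
Product: 7 (R)-4-(2,4,5-trimethoxybenzyl)oxolan-2-one, via hydroxy acid 6 (not isolated)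
Conditions: KOH (1 equiv), EtOH; CaCl2, NaBH4, EtOH, 0 °C → rt; then 3 M HCl, rt
Reagents that add atoms: none
Why: Calcium borohydride should reduce the methyl ester but not the potassium carboxylate, and acidification closes hydroxy acid 6 to the γ-lactone (chemoselective ester reduction, then lactonisation) without touching the stereocentre.

Step 4
Reactants: 7 (R)-4-(2,4,5-trimethoxybenzyl)oxolan-2-one
Product: 9 (3S,4R)-3-(hydroxymethyl)-4-(2,4,5-trimethoxybenzyl)oxolan-2-one, via lithium lactone enolate 8 (not isolated)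
Conditions: LDA, THF, −78 °C; CH2O (g), −78 → −30 °C; aq NH4Cl
Reagents that add atoms: formaldehyde, C=O
Why: Aldol hydroxymethylation of the lithium lactone enolate with monomeric formaldehyde, which should enter anti to the C4 benzyl group to give the trans lactone (3S), a centre that is erased again in step 6.

Step 5
Reactants: 9 (3S,4R)-3-(hydroxymethyl)-4-(2,4,5-trimethoxybenzyl)oxolan-2-one
Product: 10 (3S,4R)-3-[(tert-butyldimethylsilyloxy)methyl]-4-(2,4,5-trimethoxybenzyl)oxolan-2-one
Conditions: TBSCl, imidazole, DMF, 0 °C → rt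
Reagents that add atoms: tert-butyldimethylsilyl chloride, CC(C)(C)[Si](C)(C)Cl
Why: Standard silylation of a primary alcohol masks the hydroxyl against the bases and the organolithium used later; no stereocentre is affected.

Step 6
Reactants: 10 (3S,4R)-3-[(tert-butyldimethylsilyloxy)methyl]-4-(2,4,5-trimethoxybenzyl)oxolan-2-one
Product: 12 (4R)-3-[(tert-butyldimethylsilyloxy)methyl]-4-(2,4,5-trimethoxybenzyl)-4,5-dihydrofuran-2-yl diphenyl phosphate, via potassium lactone enolate 11 (not isolated)
Conditions: KHMDS, (PhO)2P(O)Cl, HMPA, THF, −78 °C (base added last)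
Reagents that add atoms: diphenyl chlorophosphate, O=P(Cl)(Oc1ccccc1)Oc1ccccc1
Why: O-Phosphorylation of the potassium lactone enolate under internal-quench conditions (cyclic ketene acetal phosphate formation) should outrun β-elimination of silyloxide; it flattens C3 and leaves C4 as the only stereocentre.

Step 7
Reactants: 12 (4R)-3-[(tert-butyldimethylsilyloxy)methyl]-4-(2,4,5-trimethoxybenzyl)-4,5-dihydrofuran-2-yl diphenyl phosphate
Product: 13 tert-butyldimethyl{[(4R)-2-(4,4,5,5-tetramethyl-1,3,2-dioxaborolan-2-yl)-4-(2,4,5-trimethoxybenzyl)-4,5-dihydrofuran-3-yl]methoxy}silane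
Conditions: B2pin2, PdCl2(PPh3)2 (3 mol %), PPh3 (6 mol %), KOPh, toluene, 50 °C
Reagents that add atoms: bis(pinacolato)diboron, CC1(C)OB(OC1(C)C)B1OC(C)(C)C(C)(C)O1
Why: Miyaura borylation: oxidative addition of Pd(0) into the ketene acetal C–O(phosphate) bond, transmetallation with phenoxide-activated B2pin2 and reductive elimination should give the cyclic α-alkoxy alkenylboronic ester; no stereocentre is involved.

Step 8
Reactants: 13 tert-butyldimethyl{[(4R)-2-(4,4,5,5-tetramethyl-1,3,2-dioxaborolan-2-yl)-4-(2,4,5-trimethoxybenzyl)-4,5-dihydrofuran-3-yl]methoxy}silane; 14 5-bromo-1,2,3-trimethoxybenzene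
Product: 17 (2R,3R,4R)-3-[(tert-butyldimethylsilyloxy)methyl]-2-(4,4,5,5-tetramethyl-1,3,2-dioxaborolan-2-yl)-4-(2,4,5-trimethoxybenzyl)-2-(3,4,5-trimethoxyphenyl)oxolane, via 3,4,5-trimethoxyphenyllithium 15 (not isolated), via lithium alkenyl(aryl)boronate complex 16 (not isolated)
Conditions: 14, n-BuLi, THF, −78 °C; then 13, −78 °C; then 2,4,6-collidinium triflate, CH2Cl2, −78 → −30 °C
Reagents that add atoms: none
Why: Proposed new method: bromine–lithium exchange gives aryllithium 15, which adds to the boron of 13 to form boronate complex 16; there the ring oxygen O1 and the electron-rich C2–B bond both push electron density onto C3, so the hindered pyridinium acid should protonate C3, and as oxocarbenium character develops at O1=C2 the aryl group shifts from boron to C2 antiperiplanar to the incoming proton (1,2-metallate rearrangement). The closest known reaction types are the electrophile-induced anti 1,2-migrations of alkenyl and enol ether boronate complexes (Zweifel olefination, three-component conjunctive couplings) and the acid-triggered alkyl migration in lithium vinyl- and (α-alkoxyvinyl)trialkylborates; what is new is a proton as the electrophile on a cyclic, tetrasubstituted enol ether pinacol boronate with an aryl migrating group. No ring is closed in this step. C3 is set by substrate control from C4: the 2,4,5-trimethoxybenzyl group on the adjacent sp3 carbon blocks one face of the flat O1–C2=C3 unit, so the proton should arrive anti to it and push the CH2OTBS group cis to the benzyl group; C2 then follows stereospecifically, because anti addition places the aryl group on the face opposite to the new C3–H, that is cis to CH2OTBS, and leaves boron trans to all three substituents. The step needs protonation at C3 and not at the boron-bearing C2 (secured by the enol ether polarisation), migration of aryl and not of a pinacolate oxygen (aryl is the only carbon ligand that can migrate), and high facial selectivity (secured by the C4 substituent and the bulk of the acid).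

Step 9
Reactants: 17 (2R,3R,4R)-3-[(tert-butyldimethylsilyloxy)methyl]-2-(4,4,5,5-tetramethyl-1,3,2-dioxaborolan-2-yl)-4-(2,4,5-trimethoxybenzyl)-2-(3,4,5-trimethoxyphenyl)oxolane
Product: 19 [(2R,3R,4R)-4-(2,4,5-trimethoxybenzyl)-2-(3,4,5-trimethoxyphenyl)oxolan-3-yl]methanol, via desilylated boronic ester 18 (not isolated)
Conditions: TBAF·3H2O (4 equiv), THF, 25 → 45 °C
Reagents that add atoms: none
Why: Fluoride should first cleave the silyl ether and then form the fluoroboronate, whose C2–B bond is protonated by water with retention (stereoretentive protodeboronation of a tertiary benzylic boronic ester), so hydrogen takes the place of boron on the face anti to the three cis substituents and the all-cis target results.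

## Compound list

1 | 2,4,5-trimethoxybenzaldehyde | COc1cc(OC)c(OC)cc1C=O | starting material
2 | dimethyl succinate | COC(=O)CCC(=O)OC | starting material
3 | methyl 5-oxo-2-(2,4,5-trimethoxyphenyl)oxolane-3-carboxylate (paraconic ester lactone, mixture of stereoisomers) | COC(=O)C1CC(=O)OC1c1cc(OC)c(OC)cc1OC | intermediate
4 | (E)-3-(methoxycarbonyl)-4-(2,4,5-trimethoxyphenyl)but-3-enoic acid | COC(=O)/C(CC(=O)O)=C/c1cc(OC)c(OC)cc1OC | intermediate
5 | (R)-3-(methoxycarbonyl)-4-(2,4,5-trimethoxyphenyl)butanoic acid | COc1cc(OC)c(OC)cc1C[C@H](CC(=O)O)C(=O)OC | intermediate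
6 | (R)-3-(hydroxymethyl)-4-(2,4,5-trimethoxyphenyl)butanoic acid | COc1cc(OC)c(OC)cc1C[C@H](CC(=O)O)CO | intermediate
7 | (R)-4-(2,4,5-trimethoxybenzyl)oxolan-2-one | COc1cc(OC)c(OC)cc1C[C@H]1COC(=O)C1 | intermediate
8 | lithium enolate of 7 | COc1cc(OC)c(OC)cc1C[C@H]1COC([O-])=C1.[Li+] | intermediate
9 | (3S,4R)-3-(hydroxymethyl)-4-(2,4,5-trimethoxybenzyl)oxolan-2-one | COc1cc(OC)c(OC)cc1C[C@H]1COC(=O)[C@@H]1CO | intermediate
10 | (3S,4R)-3-[(tert-butyldimethylsilyloxy)methyl]-4-(2,4,5-trimethoxybenzyl)oxolan-2-one | COc1cc(OC)c(OC)cc1C[C@H]1COC(=O)[C@@H]1CO[Si](C)(C)C(C)(C)C | intermediate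
11 | potassium enolate of 10 | COc1cc(OC)c(OC)cc1C[C@H]1COC([O-])=C1CO[Si](C)(C)C(C)(C)C.[K+] | intermediate
12 | (4R)-3-[(tert-butyldimethylsilyloxy)methyl]-4-(2,4,5-trimethoxybenzyl)-4,5-dihydrofuran-2-yl diphenyl phosphate | COc1cc(OC)c(OC)cc1C[C@H]1COC(OP(=O)(Oc2ccccc2)Oc2ccccc2)=C1CO[Si](C)(C)C(C)(C)C | intermediate
13 | tert-butyldimethyl{[(4R)-2-(4,4,5,5-tetramethyl-1,3,2-dioxaborolan-2-yl)-4-(2,4,5-trimethoxybenzyl)-4,5-dihydrofuran-3-yl]methoxy}silane | COc1cc(OC)c(OC)cc1C[C@H]1COC(B2OC(C)(C)C(C)(C)O2)=C1CO[Si](C)(C)C(C)(C)C | intermediate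
14 | 5-bromo-1,2,3-trimethoxybenzene | COc1cc(Br)cc(OC)c1OC | starting material
15 | 3,4,5-trimethoxyphenyllithium | COc1cc([Li])cc(OC)c1OC | intermediate
16 | lithium boronate complex of 13 with the 3,4,5-trimethoxyphenyl group on boron | COc1cc(OC)c(OC)cc1C[C@H]1COC([B-]2(c3cc(OC)c(OC)c(OC)c3)OC(C)(C)C(C)(C)O2)=C1CO[Si](C)(C)C(C)(C)C.[Li+] | intermediate
17 | (2R,3R,4R)-3-[(tert-butyldimethylsilyloxy)methyl]-2-(4,4,5,5-tetramethyl-1,3,2-dioxaborolan-2-yl)-4-(2,4,5-trimethoxybenzyl)-2-(3,4,5-trimethoxyphenyl)oxolane | COc1cc(OC)c(OC)cc1C[C@H]1CO[C@@](B2OC(C)(C)C(C)(C)O2)(c2cc(OC)c(OC)c(OC)c2)[C@H]1CO[Si](C)(C)C(C)(C)C | intermediate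
18 | [(2R,3R,4R)-2-(4,4,5,5-tetramethyl-1,3,2-dioxaborolan-2-yl)-4-(2,4,5-trimethoxybenzyl)-2-(3,4,5-trimethoxyphenyl)oxolan-3-yl]methanol | COc1cc(OC)c(OC)cc1C[C@H]1CO[C@@](B2OC(C)(C)C(C)(C)O2)(c2cc(OC)c(OC)c(OC)c2)[C@H]1CO | intermediate
19 | [(2R,3R,4R)-4-(2,4,5-trimethoxybenzyl)-2-(3,4,5-trimethoxyphenyl)oxolan-3-yl]methanol | COc1cc(OC)c(OC)cc1C[C@H]1CO[C@@H](c2cc(OC)c(OC)c(OC)c2)[C@H]1CO | target

## Summary

Total step count: 9. Longest linear sequence: 9 steps (1 and 2 to 19); aryl bromide 14 is used as bought.

Steps most likely to fail: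

1. Step 8 (Proposed new method). What may go wrong: protonation of the boronate complex on the face syn to the C4 benzyl group, a stepwise instead of concerted aryl shift that loses the cis relation between aryl and CH2OTBS, or protonation at the boron-bearing carbon that simply returns the enol ether. Fallback with known chemistry, setting out from 13 and 14: Suzuki–Miyaura coupling (Pd(dppf)Cl2, K3PO4, dioxane/H2O, 60 °C) should give tert-butyldimethyl{[(4R)-4-(2,4,5-trimethoxybenzyl)-2-(3,4,5-trimethoxyphenyl)-4,5-dihydrofuran-3-yl]methoxy}silane F1. Heterogeneous hydrogenation of this tetrasubstituted 2-aryl enol ether (H2, Rh/Al2O3, EtOAc) should add both hydrogens to C2 and C3 from the face anti to the C4 benzyl group and give the all-cis silyl ether tert-butyldimethyl{[(2R,3R,4R)-4-(2,4,5-trimethoxybenzyl)-2-(3,4,5-trimethoxyphenyl)oxolan-3-yl]methoxy}silane F2. TBAF in THF then removes the silyl group and the route is rejoined at 19.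

2. Step 9. What may go wrong: loss of configuration at C2 during C–B protonolysis (inversion of a free carbanion or a radical pathway), or sluggish protodeboronation of the hindered α-alkoxy boronic ester. Fallback, setting out from 17: buffered oxidation of the C–B bond (NaBO3·4H2O, THF/pH 7 buffer, 0 °C) should give the hemiketal (3R,4R)-3-[(tert-butyldimethylsilyloxy)methyl]-4-(2,4,5-trimethoxybenzyl)-2-(3,4,5-trimethoxyphenyl)oxolan-2-ol F3 (anomeric mixture). HF·pyridine (THF, 0 °C) removes the silyl group to give (3R,4R)-3-(hydroxymethyl)-4-(2,4,5-trimethoxybenzyl)-2-(3,4,5-trimethoxyphenyl)oxolan-2-ol F4. Ionic reduction of the derived 2-aryl oxocarbenium ion (Et3SiH, BF3·OEt2, CH2Cl2/MeCN, −40 °C), with hydride entering anti to the cis C3 and C4 substituents, should place the aryl group cis to both and returns to 19.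

3. Step 7. What may go wrong: slow oxidative addition into the hindered, electron-rich ketene acetal phosphate, with hydrolysis of the phosphate back to the lactone or attack of phenoxide at phosphorus. Fallback, setting out from 10: DIBAL-H reduction (CH2Cl2, −78 °C) should give the lactol (3S,4R)-3-[(tert-butyldimethylsilyloxy)methyl]-4-(2,4,5-trimethoxybenzyl)oxolan-2-ol F5 (anomeric mixture). Dehydration (MsCl, Et3N, CH2Cl2, 0 °C → reflux) gives the enol ether tert-butyldimethyl{[(4R)-4-(2,4,5-trimethoxybenzyl)-4,5-dihydrofuran-3-yl]methoxy}silane F6. Lithiation of its C2–H (t-BuLi, THF, −78 → −30 °C, kept cold and short to limit ring lithiation of the trimethoxyarene) and trapping with 2-isopropoxy-4,4,5,5-tetramethyl-1,3,2-dioxaborolane rejoins the route at 13.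

Further compounds

F1 | step 8 | tert-butyldimethyl{[(4R)-4-(2,4,5-trimethoxybenzyl)-2-(3,4,5-trimethoxyphenyl)-4,5-dihydrofuran-3-yl]methoxy}silane | COc1cc(OC)c(OC)cc1C[C@H]1COC(c2cc(OC)c(OC)c(OC)c2)=C1CO[Si](C)(C)C(C)(C)C
F2 | step 8 | tert-butyldimethyl{[(2R,3R,4R)-4-(2,4,5-trimethoxybenzyl)-2-(3,4,5-trimethoxyphenyl)oxolan-3-yl]methoxy}silane | COc1cc(OC)c(OC)cc1C[C@H]1CO[C@@H](c2cc(OC)c(OC)c(OC)c2)[C@H]1CO[Si](C)(C)C(C)(C)C
F3 | step 9 | (3R,4R)-3-[(tert-butyldimethylsilyloxy)methyl]-4-(2,4,5-trimethoxybenzyl)-2-(3,4,5-trimethoxyphenyl)oxolan-2-ol (anomeric mixture) | COc1cc(OC)c(OC)cc1C[C@H]1COC(O)(c2cc(OC)c(OC)c(OC)c2)[C@H]1CO[Si](C)(C)C(C)(C)C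
F4 | step 9 | (3R,4R)-3-(hydroxymethyl)-4-(2,4,5-trimethoxybenzyl)-2-(3,4,5-trimethoxyphenyl)oxolan-2-ol (anomeric mixture) | COc1cc(OC)c(OC)cc1C[C@H]1COC(O)(c2cc(OC)c(OC)c(OC)c2)[C@H]1CO
F5 | step 7 | (3S,4R)-3-[(tert-butyldimethylsilyloxy)methyl]-4-(2,4,5-trimethoxybenzyl)oxolan-2-ol (anomeric mixture) | COc1cc(OC)c(OC)cc1C[C@H]1COC(O)[C@@H]1CO[Si](C)(C)C(C)(C)C
F6 | step 7 | tert-butyldimethyl{[(4R)-4-(2,4,5-trimethoxybenzyl)-4,5-dihydrofuran-3-yl]methoxy}silane | COc1cc(OC)c(OC)cc1C[C@H]1COC=C1CO[Si](C)(C)C(C)(C)C
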